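**Retrosynthetic overview**

1. The route rests on the pentasubstituted benzo ring of the flavene (C4a′, C5′–C8′, C8a′; oxygen on C5′, C7′, C8′, C8a′, carbon on C4a′). It is cut into the vinylketene from 3,4-dimethoxycyclobutenone and a methoxyalkyne that carries C4′ (bonds C8a′–C4a′, C5′–C6′, C8′–C8a′); the O1′–C2′ bond of the pyran is closed last by cyclodehydration.
2. The ynol ether comes from conjugate addition of a methoxyethynylalane to the alkylidene β-keto ester of the eudesmane 1-carbaldehyde. The allyl ester is a traceless activating group whose cis carbonyl enforces A1,3 control at C4′.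
3. The decalin comes from an intramolecular Diels–Alder reaction of a trienoate made from (R)-limonene (ozonolysis, three olefinations), forming C5–C10 and C1–C2; epoxidation and hydride opening set the C4 carbinol.
4. Ring order: rings A and B of the eudesmane together, then the benzene ring, then the 4H-pyran ring.

Key step: step 16

Remark: eudesmane numbering is used for the decalin (C1–C5 and C10 = ring A, C5–C10 = ring B, C14 = methyl on C10, C15 = methyl on C4, C11–C13 = isopropenyl on C7, β = face of C14); primed numbers are 4H-chromene positions.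
Remark: by the CIP rules the propargylic carbon of 22 and 23 and the benzylic carbon of 31 and 32 are R (alkynyl or aryl > eudesmyl > CH2); this is the same spatial arrangement as 4′S in the target.

**Route**

Step 1
Reactants: 1 (R)-(+)-limonene
Product: 3 (3R)-6-oxo-3-(prop-1-en-2-yl)heptanal, via limonene ozonide 2 (not isolated)
Conditions: O3 (1.0 equiv), CH2Cl2, −78 °C; then PPh3, −78 → 25 °C
Reagents that add atoms: ozone, [O-][O+]=O
Why: Ozone attacks the electron-rich trisubstituted ring alkene faster than the 1,1-disubstituted isopropenyl group, and reductive cleavage of the ozonide gives the keto aldehyde with the future C7 centre (R) untouched (chemoselective ozonolysis).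

Step 2
Reactants: 3 (3R)-6-oxo-3-(prop-1-en-2-yl)heptanal
Product: 4 (2E,5R)-2-methyl-8-oxo-5-(prop-1-en-2-yl)non-2-enal
Conditions: Ph3P=C(CH3)CHO (1.2 equiv), toluene, 90 °C
Reagents that add atoms: 2-(triphenylphosphoranylidene)propanal, CC(C=O)=P(c1ccccc1)(c1ccccc1)c1ccccc1
Why: Wittig reaction of the stabilised ylide is selective for the aldehyde over the methyl ketone and should give the E-trisubstituted enal.

Step 3
Reactants: 4 (2E,5R)-2-methyl-8-oxo-5-(prop-1-en-2-yl)non-2-enal
Product: 5 (5R,7E)-8-methyl-5-(prop-1-en-2-yl)deca-7,9-dien-2-one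
Conditions: Ph3PCH3Br, KN(SiMe3)2, THF, 0 °C; then 4, −78 → −20 °C
Reagents that add atoms: methyltriphenylphosphonium bromide, C[P+](c1ccccc1)(c1ccccc1)c1ccccc1.[Br-]
Why: At low temperature the non-stabilised ylide (1.05 equiv) methylenates the aldehyde much faster than the methyl ketone (Wittig methylenation), giving the E-2-methyl-1,3-diene.

Step 4
Reactants: 5 (5R,7E)-8-methyl-5-(prop-1-en-2-yl)deca-7,9-dien-2-one
Product: 6 ethyl (2E,6R,8E)-3,9-dimethyl-6-(prop-1-en-2-yl)undeca-2,8,10-trienoate
Conditions: (EtO)2P(O)CH2CO2Et, NaH, THF, 0 → 50 °C; chromatography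
Reagents that add atoms: triethyl phosphonoacetate, CCOC(=O)CP(=O)(OCC)OCC
Why: Horner–Wadsworth–Emmons olefination of the methyl ketone should favour the 2E ester, the geometry that places the ester cis to the future C14 methyl; the minor 2Z isomer would be removed by chromatography.

Step 5
Reactants: 6 ethyl (2E,6R,8E)-3,9-dimethyl-6-(prop-1-en-2-yl)undeca-2,8,10-trienoate
Product: 7 ethyl 5αH-eudesma-3,11-diene-1β-carboxylate
Conditions: toluene (0.01 M), BHT (cat.), 180 °C, sealed tube
Reagents that add atoms: none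
Why: Intramolecular Diels–Alder reaction of the 1,7,9-decatriene closes rings A and B together (C5–C10 and C1–C2): the four-carbon tether adopts a chair with the isopropenyl group equatorial, the endo orientation of the E-ester leads to the trans ring fusion, and suprafacial addition sets C10 (β-methyl), C5 (α-H) and C1 (β-ester, cis to C14) relative to C7.

Step 6
Reactants: 7 ethyl 5αH-eudesma-3,11-diene-1β-carboxylate
Product: 8 ethyl 3α,4α-epoxy-5αH-eudesm-11-ene-1β-carboxylate
Conditions: mCPBA (1.05 equiv), NaHCO3, CH2Cl2, −20 → 0 °C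
Reagents that add atoms: mCPBA, OOC(=O)c1cccc(Cl)c1
Why: Prilezhaev epoxidation is faster at the trisubstituted C3=C4 alkene than at the isopropenyl group and should occur on the α face, opposite the axial C14 methyl, which fixes the C4 oxygen as α.

Step 7
Reactants: 8 ethyl 3α,4α-epoxy-5αH-eudesm-11-ene-1β-carboxylate
Product: 9 1β-(hydroxymethyl)-5αH-eudesm-11-en-4α-ol
Conditions: LiAlH4, THF, 0 °C → reflux; aqueous NaOH work-up
Reagents that add atoms: none
Why: Hydride opens the trisubstituted epoxide at the secondary C3 (attack at C4 is tertiary and blocked by C14), leaving the oxygen on C4 as the equatorial 4α-alcohol with the 4β-methyl, and the same reagent reduces the ester to the primary alcohol.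

Step 8
Reactants: 9 1β-(hydroxymethyl)-5αH-eudesm-11-en-4α-ol
Product: 10 4α-hydroxy-5αH-eudesm-11-ene-1β-carbaldehyde
Conditions: Dess–Martin periodinane, NaHCO3, CH2Cl2, 0 → 25 °C
Reagents that add atoms: none
Why: Dess–Martin oxidation converts the primary alcohol into the aldehyde while the tertiary alcohol cannot react, and the equatorial 1β-formyl group is the thermodynamic epimer.

Step 9
Reactants: 11 ethyl 3-oxo-3-phenylpropanoate; 12 prop-2-en-1-ol
Product: 13 prop-2-en-1-yl 3-oxo-3-phenylpropanoate (allyl benzoylacetate)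
Conditions: 12 (5 equiv), DMAP (10 mol %), toluene, reflux (−EtOH)
Reagents that add atoms: none
Why: DMAP-catalysed transesterification of a β-keto ester, driven by distilling off ethanol.

Step 10
Reactants: 10 4α-hydroxy-5αH-eudesm-11-ene-1β-carbaldehyde; 13 allyl benzoylacetate
Product: 14 allyl 2-benzoyl-3-(4α-hydroxyeudesm-11-en-1β-yl)prop-2-enoate (E/Z mixture)
Conditions: piperidine (0.2 equiv), AcOH (0.2 equiv), benzene, reflux, Dean–Stark
Reagents that add atoms: none
Why: Knoevenagel condensation gives the doubly activated alkene, in which one carbonyl group is necessarily cis to C1 in either isomer; this is what enforces A1,3 control in step 12.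

Step 11
Reactants: 15 2-chloro-1,1-dimethoxyethane
Product: 17 methoxyethyne, via sodium methoxyacetylide 16 (not isolated)
Conditions: NaNH2 (3 equiv), liquid NH3, −33 °C; then cold aqueous NaCl, distillation
Reagents that add atoms: none
Why: Successive β-eliminations of methanol and HCl followed by deprotonation give the sodium acetylide, which is protonated on aqueous quench (elimination route to ynol ethers from α-halo acetals).

Step 12
Reactants: 14 allyl 2-benzoyl-3-(4α-hydroxyeudesm-11-en-1β-yl)prop-2-enoate; 17 methoxyethyne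
Product: 20 allyl 2-benzoyl-3-(4α-hydroxyeudesm-11-en-1β-yl)-5-methoxypent-4-ynoate (both epimers at C2), via lithium methoxyacetylide 18 (not isolated), via diethyl(methoxyethynyl)alane 19 (not isolated)
Conditions: 17 (3.3 equiv), n-BuLi (3.0 equiv), Et2O, −78 °C; Et2AlCl (3.0 equiv), −78 → 0 °C; then 14, toluene, −78 → 0 °C; aqueous KNaC4H4O6
Reagents that add atoms: none
Why: Alkynylalane conjugate addition to the aluminium-bound s-cis alkylidene β-keto ester: A1,3 strain with the cis carbonyl group holds C1–H in the alkene plane, so the alkynyl group should attack C4′ anti to the quaternary C10 (from the C2 side), which gives the C4′ configuration of the target; the excess reagent covers the free hydroxyl.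

Step 13
Reactants: 20 allyl 2-benzoyl-3-(4α-hydroxyeudesm-11-en-1β-yl)-5-methoxypent-4-ynoate
Product: 22 (3R)-3-(4α-hydroxyeudesm-11-en-1β-yl)-5-methoxy-1-phenylpent-4-yn-1-one, via β-keto acid 21 (not isolated)
Conditions: Pd(PPh3)4 (5 mol %), morpholine (3 equiv), THF, 25 → 40 °C
Reagents that add atoms: none
Why: Tsuji–Trost deallylation with zerovalent palladium and morpholine frees the β-keto acid, which decarboxylates under basic conditions that spare the ynol ether and C4′; the epimeric α-carbon becomes CH2.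

Step 14
Reactants: 22 (3R)-3-(4α-hydroxyeudesm-11-en-1β-yl)-5-methoxy-1-phenylpent-4-yn-1-one
Product: 23 (3R)-5-methoxy-1-phenyl-3-[4α-(trimethylsilyloxy)eudesm-11-en-1β-yl]pent-4-yn-1-one
Conditions: 1-(trimethylsilyl)imidazole, CH2Cl2, 25 °C
Reagents that add atoms: 1-(trimethylsilyl)imidazole, C[Si](C)(C)n1ccnc1
Why: Silyl transfer from the N-silylimidazole protects the tertiary alcohol under non-acidic conditions that the ynol ether and the ketone tolerate.

Step 15
Reactants: 24 methoxyacetyl chloride; 17 methoxyethyne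
Product: 26 3,4-dimethoxycyclobut-2-en-1-one (racemic), via methoxyketene 25 (not isolated)
Conditions: Et3N (slow addition), 17 (4 equiv), Et2O, 0 → 25 °C
Reagents that add atoms: none
Why: Dehydrochlorination gives methoxyketene, which undergoes a regioselective [2+2] cycloaddition with the ynol ether (ketene carbonyl carbon to the unsubstituted alkyne carbon) to give the 3,4-dimethoxycyclobutenone.

Step 16
Reactants: 23 (3R)-5-methoxy-1-phenyl-3-[4α-(trimethylsilyloxy)eudesm-11-en-1β-yl]pent-4-yn-1-one; 26 3,4-dimethoxycyclobut-2-en-1-one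
Product: 31 (3R)-3-(2-hydroxy-3,4,6-trimethoxyphenyl)-1-phenyl-3-[4α-(trimethylsilyloxy)eudesm-11-en-1β-yl]propan-1-one, via dimethoxyvinylketene 27 (not isolated), via vinylcyclobutenone adduct 28 (not isolated), via dienylketene 29 (not isolated), via cyclohexadienone 30 (not isolated)
Conditions: 26 (1.5 equiv), toluene (0.4 M), 80 °C, then 110 °C
Reagents that add atoms: none
Why: On heating, 26 undergoes 4π-electrocyclic opening (C4 methoxy group rotating outward) to vinylketene 27, whose ketene C=C adds [2+2] to the ynol ether of 23 to give 4-vinylcyclobutenone 28; a second 4π opening gives dienylketene 29, and 6π-electrocyclisation followed by tautomerisation of dienone 30 delivers the phenol. This is a Danheiser benzannulation of a cyclobutenone with an alkoxyalkyne, the closest known reaction type, applied here to a 4-alkoxycyclobutenone and a ketone-bearing ynol ether that have not been tried in it. The benzene ring (C4a′, C5′–C8′, C8a′) is closed by the thermal disrotatory 6π-electrocyclisation that forms C8′–C8a′, after the [2+2] step has formed C8a′–C4a′ and C5′–C6′. No stereocentre is created (those in 28 and 30 are transient), and the neutral conditions leave the propargylic C4′ untouched. The one selectivity needed is the regiochemistry of the [2+2] step, secured by the polarisation of the ynol ether: its nucleophilic, alkyl-bearing carbon bonds to the electrophilic ketene carbon, so the free OH lands on C8a′ ortho to the C4′ chain and the methoxy groups on C5′, C7′ and C8′. The C4 hydroxyl is masked as its trimethylsilyl ether so that it cannot capture the ketenes, and the di-ortho-substituted phenol formed should be slow to do so.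

Step 17
Reactants: 31 (3R)-3-(2-hydroxy-3,4,6-trimethoxyphenyl)-1-phenyl-3-[4α-(trimethylsilyloxy)eudesm-11-en-1β-yl]propan-1-one
Product: 34 (4′S)-4′-(4α-hydroxyeudesm-11-en-1β-yl)-5′,7′,8′-trimethoxy-2′-phenyl-4′H-chromene (target), via desilylated keto phenol 32 (not isolated), via cyclic hemiketal 33 (not isolated)
Conditions: PPTS (0.2 equiv), toluene, 60 °C; then 4 Å molecular sieves
Reagents that add atoms: none
Why: Mild acid cleaves the silyl ether (the water released by the cyclisation serves as acceptor), the phenol adds to the phenyl ketone to give the hemiketal, and acid-catalysed dehydration gives the conjugated 2-phenyl-4H-pyran (cyclodehydration) without touching the tertiary alcohol, the isopropenyl group or C4′.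

**Compound list**

1 | (R)-(+)-limonene | C=C(C)[C@@H]1CCC(C)=CC1 | starting material
2 | limonene 1,2-ozonide (1,2,4-trioxolane across the ring alkene; both diastereomers) | C=C(C)[C@@H]1CCC2(C)OOC(C1)O2 | intermediate
3 | (3R)-6-oxo-3-(prop-1-en-2-yl)heptanal | C=C(C)[C@@H](CC=O)CCC(C)=O | intermediate
4 | (2E,5R)-2-methyl-8-oxo-5-(prop-1-en-2-yl)non-2-enal | C=C(C)[C@@H](C/C=C(C)/C=O)CCC(C)=O | intermediate
5 | (5R,7E)-8-methyl-5-(prop-1-en-2-yl)deca-7,9-dien-2-one | C=C(C)[C@@H](C/C=C(C)/C=C)CCC(C)=O | intermediate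
6 | ethyl (2E,6R,8E)-3,9-dimethyl-6-(prop-1-en-2-yl)undeca-2,8,10-trienoate | C=C(C)[C@@H](C/C=C(C)/C=C)CC/C(C)=C/C(=O)OCC | intermediate
7 | ethyl 5αH-eudesma-3,11-diene-1β-carboxylate (trans-decalin, 10β-methyl, 7β-isopropenyl) | C=C(C)[C@@H]1CC[C@]2(C)[C@@H](C1)C(C)=CC[C@H]2C(=O)OCC | intermediate
8 | ethyl 3α,4α-epoxy-5αH-eudesm-11-ene-1β-carboxylate | C=C(C)[C@@H]1CC[C@]2(C)[C@@H](C1)[C@]1(C)O[C@@H]1C[C@H]2C(=O)OCC | intermediate
9 | 1β-(hydroxymethyl)-5αH-eudesm-11-en-4α-ol | C=C(C)[C@@H]1CC[C@]2(C)[C@@H](C1)[C@](C)(O)CC[C@H]2CO | intermediate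
10 | 4α-hydroxy-5αH-eudesm-11-ene-1β-carbaldehyde | C=C(C)[C@@H]1CC[C@]2(C)[C@@H](C1)[C@](C)(O)CC[C@H]2C=O | intermediate
11 | ethyl 3-oxo-3-phenylpropanoate (ethyl benzoylacetate) | CCOC(=O)CC(=O)c1ccccc1 | starting material
12 | prop-2-en-1-ol (allyl alcohol) | C=CCO | starting material
13 | prop-2-en-1-yl 3-oxo-3-phenylpropanoate (allyl benzoylacetate) | C=CCOC(=O)CC(=O)c1ccccc1 | intermediate
14 | allyl 2-benzoyl-3-(4α-hydroxyeudesm-11-en-1β-yl)prop-2-enoate (E/Z mixture) | C=C(C)[C@@H]1CC[C@]2(C)[C@@H](C1)[C@](C)(O)CC[C@H]2C=C(C(=O)c1ccccc1)C(=O)OCC=C | intermediate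
15 | 2-chloro-1,1-dimethoxyethane (chloroacetaldehyde dimethyl acetal) | COC(CCl)OC | starting material
16 | sodium methoxyacetylide | [Na+].[C-]#COC | intermediate
17 | methoxyethyne | C#COC | intermediate
18 | lithium methoxyacetylide | [Li]C#COC | intermediate
19 | diethyl(methoxyethynyl)alane | CC[Al](CC)C#COC | intermediate
20 | allyl 2-benzoyl-3-(4α-hydroxyeudesm-11-en-1β-yl)-5-methoxypent-4-ynoate (C3 as in 22; both epimers at C2) | C=C(C)[C@@H]1CC[C@]2(C)[C@@H](C1)[C@](C)(O)CC[C@H]2[C@@H](C(C(=O)c1ccccc1)C(=O)OCC=C)C#COC | intermediate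
21 | 2-benzoyl-3-(4α-hydroxyeudesm-11-en-1β-yl)-5-methoxypent-4-ynoic acid (both epimers at C2) | C=C(C)[C@@H]1CC[C@]2(C)[C@@H](C1)[C@](C)(O)CC[C@H]2[C@@H](C(C(=O)c1ccccc1)C(=O)O)C#COC | intermediate
22 | (3R)-3-(4α-hydroxyeudesm-11-en-1β-yl)-5-methoxy-1-phenylpent-4-yn-1-one | C=C(C)[C@@H]1CC[C@]2(C)[C@@H](C1)[C@](C)(O)CC[C@H]2[C@@H](CC(=O)c1ccccc1)C#COC | intermediate
23 | (3R)-5-methoxy-1-phenyl-3-[4α-(trimethylsilyloxy)eudesm-11-en-1β-yl]pent-4-yn-1-one | C=C(C)[C@@H]1CC[C@]2(C)[C@@H](C1)[C@](C)(O[Si](C)(C)C)CC[C@H]2[C@@H](CC(=O)c1ccccc1)C#COC | intermediate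
24 | methoxyacetyl chloride | COCC(=O)Cl | starting material
25 | methoxyketene | COC=C=O | intermediate
26 | 3,4-dimethoxycyclobut-2-en-1-one (racemic) | COC1C(=O)C=C1OC | intermediate
27 | (3Z)-3,4-dimethoxybuta-1,3-dien-1-one (vinylketene) | O=C=C/C(OC)=C/OC | intermediate
28 | 4-(1,2-dimethoxyvinyl)-3-methoxycyclobut-2-en-1-one carrying the C4′ chain of 23 at C2 (both epimers at C4 of the four-membered ring) | C=C(C)[C@@H]1CC[C@]2(C)[C@@H](C1)[C@](C)(O[Si](C)(C)C)CC[C@H]2[C@@H](CC(=O)c1ccccc1)C1=C(OC)C(/C(OC)=C/OC)C1=O | intermediate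
29 | 3,5,6-trimethoxyhexa-1,3,5-trien-1-one carrying the C4′ chain of 23 at C2 (dienylketene) | C=C(C)[C@@H]1CC[C@]2(C)[C@@H](C1)[C@](C)(O[Si](C)(C)C)CC[C@H]2[C@@H](CC(=O)c1ccccc1)C(=C=O)/C(OC)=C\C(OC)=C\OC | intermediate
30 | 3,5,6-trimethoxycyclohexa-2,4-dien-1-one carrying the C4′ chain of 23 at C2 (both epimers at C6 of the dienone) | C=C(C)[C@@H]1CC[C@]2(C)[C@@H](C1)[C@](C)(O[Si](C)(C)C)CC[C@H]2[C@@H](CC(=O)c1ccccc1)C1=C(OC)C=C(OC)C(OC)C1=O | intermediate
31 | (3R)-3-(2-hydroxy-3,4,6-trimethoxyphenyl)-1-phenyl-3-[4α-(trimethylsilyloxy)eudesm-11-en-1β-yl]propan-1-one | C=C(C)[C@@H]1CC[C@]2(C)[C@@H](C1)[C@](C)(O[Si](C)(C)C)CC[C@H]2[C@@H](CC(=O)c1ccccc1)c1c(OC)cc(OC)c(OC)c1O | intermediate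
32 | (3R)-3-(4α-hydroxyeudesm-11-en-1β-yl)-3-(2-hydroxy-3,4,6-trimethoxyphenyl)-1-phenylpropan-1-one | C=C(C)[C@@H]1CC[C@]2(C)[C@@H](C1)[C@](C)(O)CC[C@H]2[C@@H](CC(=O)c1ccccc1)c1c(OC)cc(OC)c(OC)c1O | intermediate
33 | 4′-(4α-hydroxyeudesm-11-en-1β-yl)-5′,7′,8′-trimethoxy-2′-phenylchroman-2′-ol (hemiketal, both epimers at C2′) | C=C(C)[C@@H]1CC[C@]2(C)[C@@H](C1)[C@](C)(O)CC[C@H]2[C@H]1CC(O)(c2ccccc2)Oc2c(OC)c(OC)cc(OC)c21 | intermediate
34 | (4′S)-4′-(4α-hydroxyeudesm-11-en-1β-yl)-5′,7′,8′-trimethoxy-2′-phenyl-4′H-chromene | C=C(C)[C@@H]1CC[C@]2(C)[C@@H](C1)[C@](C)(O)CC[C@H]2[C@H]1C=C(c2ccccc2)Oc2c(OC)c(OC)cc(OC)c21 | target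

**Step count**

Total: 17 steps. Longest linear sequence: 14 steps from (R)-limonene (steps 1–8, 10, 12, 13, 14, 16, 17).

**Steps most likely to fail**

1. Step 16. The vinylketene may be lost to self-reaction before the [2+2] step, or the 4-methoxycyclobutenone may decompose before it opens. Fallback, setting out from 23 and coming back at 31: the same vinylketene is made by elimination instead of ring opening. Commercial methyl 4-methoxyacetoacetate is converted with HC(OMe)3 and catalytic H2SO4 in MeOH into methyl (E)-3,4-dimethoxybut-2-enoate F1. Saponification (LiOH, THF–H2O) gives (E)-3,4-dimethoxybut-2-enoic acid F2, and (COCl)2 with catalytic DMF gives (E)-3,4-dimethoxybut-2-enoyl chloride F3. Slow addition of F3 and excess Et3N to 23 in toluene at 80 °C should give vinylketene 27 by 1,4-dehydrochlorination in the presence of the ynol ether; the same [2+2], 4π and 6π sequence then leads to 31.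

2. Step 12. The alane may attack the benzoyl carbonyl 1,2 or fail to reach the hindered β-carbon, and facial discrimination may erode. Fallback, setting out from 10 and coming back at 22: a more electrophilic, ketone-free acceptor is used and the benzoyl group is installed last. Knoevenagel condensation of 10 with Meldrum's acid (pyrrolidinium acetate, benzene, 25 °C) gives 5-[(4α-hydroxyeudesm-11-en-1β-yl)methylidene]-2,2-dimethyl-1,3-dioxane-4,6-dione F4, which keeps a cis carbonyl and therefore the same A1,3 control. Lithium methoxyacetylide 18 (2.2 equiv, THF, −78 °C) adds directly to give the alkynyl Meldrum's acid adduct F5. Heating F5 with MeNHOMe in pyridine (90 °C) opens the dioxanedione and decarboxylates to the Weinreb amide (3R)-3-(4α-hydroxyeudesm-11-en-1β-yl)-N,5-dimethoxy-N-methylpent-4-ynamide F6, and PhMgBr (excess, THF, 0 °C) gives 22.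

3. Step 5. At 180 °C the trans- and cis-fused (endo and exo) transition states may not be separated well enough. Fallback, setting out from 6 and coming back at 9: the dienophile is changed to an enal so that the cycloaddition can run under Lewis acid catalysis at low temperature. Reduction of 6 with (i-Bu)2AlH (CH2Cl2, −78 °C) gives (2E,6R,8E)-3,9-dimethyl-6-(prop-1-en-2-yl)undeca-2,8,10-trien-1-ol F7, and MnO2 gives the trienal F8. Me2AlCl (CH2Cl2, −78 → −20 °C) should then give the endo, trans-fused 5αH-eudesma-3,11-diene-1β-carbaldehyde F9. NaBH4 gives the primary alcohol F10, mCPBA the 3α,4α-epoxy alcohol F11, and LiAlH4 (THF, reflux) opens the epoxide to diol 9.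

**Further compounds**

F1 | step 16 | methyl (E)-3,4-dimethoxybut-2-enoate | COC/C(OC)=C\C(=O)OC
F2 | step 16 | (E)-3,4-dimethoxybut-2-enoic acid | COC/C(OC)=C\C(=O)O
F3 | step 16 | (E)-3,4-dimethoxybut-2-enoyl chloride | COC/C(OC)=C\C(=O)Cl
F4 | step 12 | 5-[(4α-hydroxyeudesm-11-en-1β-yl)methylidene]-2,2-dimethyl-1,3-dioxane-4,6-dione | C=C(C)[C@@H]1CC[C@]2(C)[C@@H](C1)[C@](C)(O)CC[C@H]2C=C1C(=O)OC(C)(C)OC1=O
F5 | step 12 | 5-[1-(4α-hydroxyeudesm-11-en-1β-yl)-3-methoxyprop-2-yn-1-yl]-2,2-dimethyl-1,3-dioxane-4,6-dione (propargylic centre as in 22) | C=C(C)[C@@H]1CC[C@]2(C)[C@@H](C1)[C@](C)(O)CC[C@H]2[C@@H](C1C(=O)OC(C)(C)OC1=O)C#COC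
F6 | step 12 | (3R)-3-(4α-hydroxyeudesm-11-en-1β-yl)-N,5-dimethoxy-N-methylpent-4-ynamide | C=C(C)[C@@H]1CC[C@]2(C)[C@@H](C1)[C@](C)(O)CC[C@H]2[C@@H](CC(=O)N(C)OC)C#COC
F7 | step 5 | (2E,6R,8E)-3,9-dimethyl-6-(prop-1-en-2-yl)undeca-2,8,10-trien-1-ol | C=C(C)[C@@H](C/C=C(C)/C=C)CC/C(C)=C/CO
F8 | step 5 | (2E,6R,8E)-3,9-dimethyl-6-(prop-1-en-2-yl)undeca-2,8,10-trienal | C=C(C)[C@@H](C/C=C(C)/C=C)CC/C(C)=C/C=O
F9 | step 5 | 5αH-eudesma-3,11-diene-1β-carbaldehyde | C=C(C)[C@@H]1CC[C@]2(C)[C@@H](C1)C(C)=CC[C@H]2C=O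
F10 | step 5 | 1β-(hydroxymethyl)-5αH-eudesma-3,11-diene | C=C(C)[C@@H]1CC[C@]2(C)[C@@H](C1)C(C)=CC[C@H]2CO
F11 | step 5 | 3α,4α-epoxy-1β-(hydroxymethyl)-5αH-eudesm-11-ene | C=C(C)[C@@H]1CC[C@]2(C)[C@@H](C1)[C@]1(C)O[C@@H]1C[C@H]2CO
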